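**Plan**
- Retrosynthesis: the last step removes four benzyl ethers and a helper bromine at C5. The key disconnection then cuts O1–C8a and C4a–C4 of the upper chroman together, giving a trans-2,3-diaryloxetane (24) and 5-benzyloxy-3-bromobenzyne (30).
- Enabling feature: C4 is bonded to C5' of the lower (vestitol) ring B, ortho to the C4' methoxy and para to the C2' oxygen, so an O-aryloxetanium ion opens at C4 to a 2,4-dialkoxybenzyl cation. C4a and C8a are adjacent carbons of upper ring A, so ring A can enter as an aryne.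
- The oxetane is cut back to a 1,3-diol and then, by an auxiliary-controlled anti-aldol, to the arylacetyl imide 19 and the isoflavan aldehyde 11.
- Forward ring order: the lower pyran ring (O-alkylation, intramolecular Wittig, asymmetric hydrogenation), then the oxetane, then the upper pyran ring when ring A is inserted.
- Stereochemistry: lower C3 from the iridium catalyst; upper C3 from the oxazolidinone auxiliary; upper C4 from C3 by A(1,3) strain in the ring closure (3,4-trans).

Key step: step 19

Assumption: the (S)-phosphino-oxazoline ligand in step 7 is taken to deliver the 3R isoflavan; if the sense is opposite, the (R)-ligand is used.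

Abbreviations in names: Ar1 = 4-(benzyloxy)-5-[(3R)-7-(benzyloxy)chroman-3-yl]-2-methoxyphenyl; Ar2 = 3-(benzyloxy)-2,4-dimethoxyphenyl.

**Lower isoflavan aldehyde**

Step 1
Reactants: 1 paeonol [1-(2-hydroxy-4-methoxyphenyl)ethanone]
Product: 2 1-(5-bromo-2-hydroxy-4-methoxyphenyl)ethanone
Conditions: NBS (1.0 equiv), MeCN, 0 → 25 °C
Reagents that add atoms: N-bromosuccinimide, O=C1CCC(=O)N1Br
Why: electrophilic aromatic bromination should go para to the free phenol and ortho to the methoxy group, the site between the two oxygens being hindered.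

Step 2
Reactants: 2 1-(5-bromo-2-hydroxy-4-methoxyphenyl)ethanone
Product: 3 1-[2-(benzyloxy)-5-bromo-4-methoxyphenyl]ethanone
Conditions: BnBr, K2CO3, DMF, 60 °C
Reagents that add atoms: benzyl bromide, BrCc1ccccc1
Why: Williamson O-benzylation of the phenol.

Step 3
Reactants: 3 1-[2-(benzyloxy)-5-bromo-4-methoxyphenyl]ethanone
Product: 4 1-[2-(benzyloxy)-5-bromo-4-methoxyphenyl]-2-bromoethanone
Conditions: CuBr2 (2.1 equiv), EtOAc/CHCl3, reflux
Reagents that add atoms: copper dibromide, Br[Cu]Br
Why: α-bromination of the aryl methyl ketone through its enol, which stops cleanly at the monobromide with this reagent.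

Step 4
Reactants: 5 4-(benzyloxy)-2-hydroxybenzaldehyde
Product: 6 5-(benzyloxy)-2-(hydroxymethyl)phenol
Conditions: NaBH4, MeOH/THF, 0 °C
Reagents that add atoms: none
Why: borohydride reduction of the aldehyde to the benzylic alcohol.

Step 5
Reactants: 6 5-(benzyloxy)-2-(hydroxymethyl)phenol
Product: 7 [4-(benzyloxy)-2-hydroxybenzyl]triphenylphosphonium bromide
Conditions: PPh3·HBr, MeCN, reflux
Reagents that add atoms: triphenylphosphine hydrobromide, [Br-].[PH+](c1ccccc1)(c1ccccc1)c1ccccc1
Why: the electron-rich ortho-hydroxybenzyl alcohol ionises under acid and is trapped by triphenylphosphine, the standard preparation of (2-hydroxybenzyl)phosphonium salts.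

Step 6
Reactants: 4 1-[2-(benzyloxy)-5-bromo-4-methoxyphenyl]-2-bromoethanone; 7 [4-(benzyloxy)-2-hydroxybenzyl]triphenylphosphonium bromide
Product: 9 7-(benzyloxy)-3-[2-(benzyloxy)-5-bromo-4-methoxyphenyl]-2H-chromene, via phenacyl ether phosphonium bromide 8 (not isolated)
Conditions: K2CO3, DMF, 25 °C; then KOtBu, THF, 0 → 60 °C
Reagents that add atoms: none
Why: phenoxide O-alkylation by the phenacyl bromide followed by intramolecular Wittig olefination of the benzylic ylide with the aryl ketone closes the pyran ring as a 3-aryl-2H-chromene (isoflav-3-ene).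

Step 7
Reactants: 9 7-(benzyloxy)-3-[2-(benzyloxy)-5-bromo-4-methoxyphenyl]-2H-chromene
Product: 10 (3R)-7-(benzyloxy)-3-[2-(benzyloxy)-5-bromo-4-methoxyphenyl]chromane
Conditions: [Ir(cod)((S)-tBu-PHOX)]BArF (2 mol%; cod = 1,5-cyclooctadiene, BArF = tetrakis[3,5-bis(trifluoromethyl)phenyl]borate), H2 (50 bar), CH2Cl2, 25 °C
Reagents that add atoms: none
Why: iridium phosphino-oxazoline catalysed asymmetric hydrogenation of the trisubstituted isoflav-3-ene alkene leaves the aryl bromide and benzyl ethers intact, and the chiral ligand sets C3 of the lower isoflavan as R.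

Step 8
Reactants: 10 (3R)-7-(benzyloxy)-3-[2-(benzyloxy)-5-bromo-4-methoxyphenyl]chromane
Product: 11 4-(benzyloxy)-5-[(3R)-7-(benzyloxy)chroman-3-yl]-2-methoxybenzaldehyde (Ar1–CHO)
Conditions: n-BuLi (1.1 equiv), THF, −78 °C; then DMF, −78 → 0 °C; dilute aq HCl
Reagents that add atoms: N,N-dimethylformamide, CN(C)C=O
Why: bromine–lithium exchange gives an aryllithium stabilised by the ortho methoxy group, and its formylation with DMF places the aldehyde carbon (the later C4) on C5' without touching the remote stereocentre.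

**Arylacetyl imide**

Step 9
Reactants: 12 2,6-dimethoxyphenol
Product: 13 2-(benzyloxy)-1,3-dimethoxybenzene
Conditions: BnBr, K2CO3, DMF, 50 °C
Reagents that add atoms: benzyl bromide, BrCc1ccccc1
Why: Williamson O-benzylation of the phenol.

Step 10
Reactants: 13 2-(benzyloxy)-1,3-dimethoxybenzene
Product: 14 3-(benzyloxy)-1-bromo-2,4-dimethoxybenzene
Conditions: NBS (1.0 equiv), MeCN, 0 → 25 °C
Reagents that add atoms: N-bromosuccinimide, O=C1CCC(=O)N1Br
Why: in a 1,2,3-trialkoxybenzene the central alkoxy group is twisted out of conjugation, so bromination goes ortho to one methoxy and para to the other, as with 1,2,3-trimethoxybenzene.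

Step 11
Reactants: 14 3-(benzyloxy)-1-bromo-2,4-dimethoxybenzene
Product: 15 tert-butyl [3-(benzyloxy)-2,4-dimethoxyphenyl]acetate
Conditions: BrZnCH2CO2tBu (1.3 equiv), Pd2(dba)3 (1 mol%), XPhos (4 mol%), THF, 50 °C
Reagents that add atoms: (2-tert-butoxy-2-oxoethyl)zinc bromide, CC(C)(C)OC(=O)C[Zn]Br
Why: palladium-catalysed cross-coupling of the aryl bromide with a Reformatsky reagent (α-arylation of an ester zinc enolate), which tolerates electron-rich, ortho-substituted bromides.

Step 12
Reactants: 15 tert-butyl [3-(benzyloxy)-2,4-dimethoxyphenyl]acetate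
Product: 16 [3-(benzyloxy)-2,4-dimethoxyphenyl]acetic acid
Conditions: TFA/CH2Cl2 (1:4), 0 → 25 °C
Reagents that add atoms: none
Why: acidolysis of the tert-butyl ester with loss of isobutene, under which the aryl benzyl ether persists.

Step 13
Reactants: 16 [3-(benzyloxy)-2,4-dimethoxyphenyl]acetic acid; 17 (R)-4-benzyloxazolidin-2-one
Product: 19 (R)-4-benzyl-3-{[3-(benzyloxy)-2,4-dimethoxyphenyl]acetyl}oxazolidin-2-one, via pivalic mixed anhydride 18 (not isolated)
Conditions: PivCl, Et3N, THF, −20 °C; then 17, LiCl, 25 °C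
Reagents that add atoms: none
Why: N-acylation of the oxazolidinone through the mixed pivalic anhydride with lithium chloride activation, the usual one-pot preparation of Evans imides.

**Assembly**

Step 14
Reactants: 19 (R)-4-benzyl-3-{[3-(benzyloxy)-2,4-dimethoxyphenyl]acetyl}oxazolidin-2-one; 11 Ar1–CHO
Product: 21 (4R)-4-benzyl-3-[(2S,3R)-3-Ar1-2-Ar2-3-hydroxypropanoyl]oxazolidin-2-one (anti), via aldol trimethylsilyl ether 20 (not isolated)
Conditions: MgCl2 (0.2 equiv), Et3N (2.5 equiv), TMSCl (2.0 equiv), EtOAc, 25 °C; then TBAF/AcOH (1:1), THF, 0 °C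
Reagents that add atoms: none
Why: Evans magnesium halide-catalysed anti-aldol reaction, in which the magnesium-chelated Z-enolate is attacked anti to the auxiliary benzyl group (setting the later upper C3), a boat-like transition state gives the anti carbinol, and silyl trapping holds the adduct of the electron-rich aldehyde.

Step 15
Reactants: 21 (4R)-4-benzyl-3-[(2S,3R)-3-Ar1-2-Ar2-3-hydroxypropanoyl]oxazolidin-2-one
Product: 22 (1R,2R)-1-Ar1-2-Ar2-propane-1,3-diol (anti)
Conditions: LiBH4, THF, MeOH (1 equiv), 0 °C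
Reagents that add atoms: none
Why: reductive cleavage of the N-acyloxazolidinone with lithium borohydride gives the primary alcohol without epimerising the α-aryl centre and returns the auxiliary.

Step 16
Reactants: 22 (1R,2R)-1-Ar1-2-Ar2-propane-1,3-diol
Product: 24 (2R,3R)-2-Ar1-3-Ar2-oxetane (trans), via primary tosylate 23 (not isolated)
Conditions: n-BuLi (1.0 equiv), THF, 0 °C; TsCl (1.0 equiv), 0 °C; then n-BuLi (1.05 equiv), 0 → 45 °C; chromatography on Et3N-deactivated silica
Reagents that add atoms: none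
Why: sulfonylation of the less hindered primary alkoxide followed by 4-exo-tet Williamson displacement by the benzylic alkoxide (a standard 1,3-diol to oxetane protocol) leaves both stereocentres untouched, so the anti-diol gives the trans-oxetane.

**Aryne precursor**

Step 17
Reactants: 25 4-(benzyloxy)phenol
Product: 26 4-(benzyloxy)-2,6-dibromophenol
Conditions: NBS (2.05 equiv), i-Pr2NH (10 mol%), CH2Cl2, 0 → 25 °C
Reagents that add atoms: N-bromosuccinimide, O=C1CCC(=O)N1Br
Why: amine-catalysed ortho-bromination of a para-blocked phenol gives the symmetrical 2,6-dibromide.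

Step 18
Reactants: 26 4-(benzyloxy)-2,6-dibromophenol
Product: 29 4-(benzyloxy)-2-bromo-6-(trimethylsilyl)phenyl trifluoromethanesulfonate, via aryl trimethylsilyl ether 27 (not isolated), via lithium silylphenolate 28 (not isolated)
Conditions: HMDS, THF, 65 °C, then evaporation; n-BuLi (1.05 equiv), THF, −78 → 25 °C; Tf2O, −78 °C
Reagents that add atoms: hexamethyldisilazane, C[Si](C)(C)N[Si](C)(C)C; trifluoromethanesulfonic anhydride, O=S(=O)(OS(=O)(=O)C(F)(F)F)C(F)(F)F
Why: O-silylation, bromine–lithium exchange at one of two equivalent C–Br bonds, retro-Brook 1,3 O-to-C silyl shift and O-triflation form the standard route to ortho-silylaryl triflates, and the symmetry of 26 removes any regiochemical question.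

**Key step and deprotection**

Step 19
Reactants: 24 (2R,3R)-2-Ar1-3-Ar2-oxetane; 29 4-(benzyloxy)-2-bromo-6-(trimethylsilyl)phenyl trifluoromethanesulfonate
Product: 33 (3R,4R)-7-(benzyloxy)-4-Ar1-3-Ar2-5-bromochromane (3,4-trans; same spatial arrangement as 3R,4S in the target, the C4 descriptor changes only because of the bromine), via 5-(benzyloxy)-3-bromobenzyne 30 (not isolated), via oxetanium aryl anion zwitterion 31 (not isolated), via benzyl cation aryl anion zwitterion 32 (not isolated)
Conditions: TBAT (tetrabutylammonium difluorotriphenylsilicate, 3 equiv), 29 (2.5 equiv, added over 6 h by syringe pump), toluene, 50 °C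
Reagents that add atoms: none
Why: Proposed new method: fluoride unmasks aryne 30, the strained and most Lewis-basic ether oxygen of oxetane 24 adds to it to give the O-aryloxetanium aryl anion 31, the C4–O bond (not the CH2–O bond) ionises because C4 sits on C5' of lower ring B ortho to the C4' methoxy and para to the C2' benzyloxy group, and the 2,4-dialkoxybenzyl cation of 32 is captured by the aryl anion at C4a, so that O1–C8a and C4a–C4 form in one operation with ring A inserted between O1 and C4. The closest known reaction types are the insertion of arynes into the benzylic C–O bond of styrene oxides to give dihydrobenzofurans and the three-component couplings in which arynes open oxetane or tetrahydrofuran through O-aryloxonium ions; the two-atom ring expansion of a 2-aryloxetane to a chroman is the new element. The dihydropyran ring closes by intramolecular anion–cation recombination at the trigonal cationic C4 in a 6-exo-trig sense (the cation π system is exocyclic to the new ring), a downhill collapse that should outrun proton loss from C3. The new stereocentre C4 is controlled by C3: in the cation the C3–H bond eclipses the aryl plane to minimise A(1,3) strain with the C6' hydrogen, the CH2O tether delivers C4a to the face anti to the C3 aryl group, and the 3,4-trans product results, which is also what direct retention from the trans-oxetane would give. The step needs oxygen attack at the aryne carbon that becomes C8a and the carbanion at C4a, which the benzyloxy group at C7, remote from the triple bond, cannot enforce; the bromine at C5, ortho to the aryne, polarises it so that the nucleophile adds meta and the anion forms ortho to bromine, and it is removed in step 20. Slow addition of 29 in a non-nucleophilic aprotic solvent keeps proton sources and competing ethers away from the aryl anion.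

Step 20
Reactants: 33 (3R,4R)-7-(benzyloxy)-4-Ar1-3-Ar2-5-bromochromane
Product: 34 target, (3R,4S)-4-{4-hydroxy-5-[(3R)-7-hydroxychroman-3-yl]-2-methoxyphenyl}-3-(3-hydroxy-2,4-dimethoxyphenyl)chroman-7-ol (3,4-trans)
Conditions: H2 (1 atm), Pd/C (10 wt%), NaOAc (2 equiv), THF/MeOH, 25 °C
Reagents that add atoms: none
Why: hydrogenolysis cleaves the four aryl benzyl ethers and the aryl C–Br helper bond in one operation, with acetate taking up HBr and no stereocentre involved.

**Compound list**

1 | paeonol, 1-(2-hydroxy-4-methoxyphenyl)ethanone | CC(=O)c1ccc(OC)cc1O | starting material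
2 | 1-(5-bromo-2-hydroxy-4-methoxyphenyl)ethanone | CC(=O)c1cc(Br)c(OC)cc1O | intermediate
3 | 1-[2-(benzyloxy)-5-bromo-4-methoxyphenyl]ethanone | CC(=O)c1cc(Br)c(OC)cc1OCc1ccccc1 | intermediate
4 | 1-[2-(benzyloxy)-5-bromo-4-methoxyphenyl]-2-bromoethanone | O=C(CBr)c1cc(Br)c(OC)cc1OCc1ccccc1 | intermediate
5 | 4-(benzyloxy)-2-hydroxybenzaldehyde | O=Cc1ccc(OCc2ccccc2)cc1O | starting material
6 | 5-(benzyloxy)-2-(hydroxymethyl)phenol | OCc1ccc(OCc2ccccc2)cc1O | intermediate
7 | [4-(benzyloxy)-2-hydroxybenzyl]triphenylphosphonium bromide | Oc1cc(OCc2ccccc2)ccc1C[P+](c1ccccc1)(c1ccccc1)c1ccccc1.[Br-] | intermediate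
8 | {4-(benzyloxy)-2-[2-(2-(benzyloxy)-5-bromo-4-methoxyphenyl)-2-oxoethoxy]benzyl}triphenylphosphonium bromide | O=C(COc1cc(OCc2ccccc2)ccc1C[P+](c1ccccc1)(c1ccccc1)c1ccccc1)c1cc(Br)c(OC)cc1OCc1ccccc1.[Br-] | intermediate
9 | 7-(benzyloxy)-3-[2-(benzyloxy)-5-bromo-4-methoxyphenyl]-2H-chromene | COc1cc(OCc2ccccc2)c(C2=Cc3ccc(OCc4ccccc4)cc3OC2)cc1Br | intermediate
10 | (3R)-7-(benzyloxy)-3-[2-(benzyloxy)-5-bromo-4-methoxyphenyl]chromane | COc1cc(OCc2ccccc2)c([C@@H]2COc3cc(OCc4ccccc4)ccc3C2)cc1Br | intermediate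
11 | 4-(benzyloxy)-5-[(3R)-7-(benzyloxy)chroman-3-yl]-2-methoxybenzaldehyde | COc1cc(OCc2ccccc2)c([C@@H]2COc3cc(OCc4ccccc4)ccc3C2)cc1C=O | intermediate
12 | 2,6-dimethoxyphenol | COc1cccc(OC)c1O | starting material
13 | 2-(benzyloxy)-1,3-dimethoxybenzene | COc1cccc(OC)c1OCc1ccccc1 | intermediate
14 | 3-(benzyloxy)-1-bromo-2,4-dimethoxybenzene | COc1ccc(Br)c(OC)c1OCc1ccccc1 | intermediate
15 | tert-butyl [3-(benzyloxy)-2,4-dimethoxyphenyl]acetate | COc1ccc(CC(=O)OC(C)(C)C)c(OC)c1OCc1ccccc1 | intermediate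
16 | [3-(benzyloxy)-2,4-dimethoxyphenyl]acetic acid | COc1ccc(CC(=O)O)c(OC)c1OCc1ccccc1 | intermediate
17 | (R)-4-benzyloxazolidin-2-one | O=C1N[C@H](Cc2ccccc2)CO1 | starting material
18 | [3-(benzyloxy)-2,4-dimethoxyphenyl]acetic pivalic anhydride | COc1ccc(CC(=O)OC(=O)C(C)(C)C)c(OC)c1OCc1ccccc1 | intermediate
19 | (R)-4-benzyl-3-{[3-(benzyloxy)-2,4-dimethoxyphenyl]acetyl}oxazolidin-2-one | COc1ccc(CC(=O)N2[C@H](Cc3ccccc3)COC2=O)c(OC)c1OCc1ccccc1 | intermediate
20 | O-trimethylsilyl ether of anti-aldol adduct 21 | O=C(N1[C@H](Cc2ccccc2)COC1=O)[C@H]([C@@H](O[Si](C)(C)C)c1cc([C@@H]2COc3cc(OCc4ccccc4)ccc3C2)c(OCc2ccccc2)cc1OC)c1ccc(OC)c(OCc2ccccc2)c1OC | intermediate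
21 | (4R)-4-benzyl-3-[(2S,3R)-3-Ar1-2-Ar2-3-hydroxypropanoyl]oxazolidin-2-one | O=C(N1[C@H](Cc2ccccc2)COC1=O)[C@H]([C@@H](O)c1cc([C@@H]2COc3cc(OCc4ccccc4)ccc3C2)c(OCc2ccccc2)cc1OC)c1ccc(OC)c(OCc2ccccc2)c1OC | intermediate
22 | (1R,2R)-1-Ar1-2-Ar2-propane-1,3-diol | OC[C@H]([C@@H](O)c1cc([C@@H]2COc3cc(OCc4ccccc4)ccc3C2)c(OCc2ccccc2)cc1OC)c1ccc(OC)c(OCc2ccccc2)c1OC | intermediate
23 | (2R,3R)-3-Ar1-2-Ar2-3-hydroxypropyl 4-methylbenzenesulfonate | Cc1ccc(S(=O)(=O)OC[C@H]([C@@H](O)c2cc([C@@H]3COc4cc(OCc5ccccc5)ccc4C3)c(OCc3ccccc3)cc2OC)c2ccc(OC)c(OCc3ccccc3)c2OC)cc1 | intermediate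
24 | (2R,3R)-2-Ar1-3-Ar2-oxetane (trans) | O1C[C@H]([C@@H]1c1cc([C@@H]2COc3cc(OCc4ccccc4)ccc3C2)c(OCc2ccccc2)cc1OC)c1ccc(OC)c(OCc2ccccc2)c1OC | intermediate
25 | 4-(benzyloxy)phenol | Oc1ccc(OCc2ccccc2)cc1 | starting material
26 | 4-(benzyloxy)-2,6-dibromophenol | Oc1c(Br)cc(OCc2ccccc2)cc1Br | intermediate
27 | [4-(benzyloxy)-2,6-dibromophenoxy]trimethylsilane | C[Si](C)(C)Oc1c(Br)cc(OCc2ccccc2)cc1Br | intermediate
28 | lithium 4-(benzyloxy)-2-bromo-6-(trimethylsilyl)phenolate | [Li+].[O-]c1c(Br)cc(OCc2ccccc2)cc1[Si](C)(C)C | intermediate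
29 | 4-(benzyloxy)-2-bromo-6-(trimethylsilyl)phenyl trifluoromethanesulfonate | C[Si](C)(C)c1cc(OCc2ccccc2)cc(Br)c1OS(=O)(=O)C(F)(F)F | intermediate
30 | 5-(benzyloxy)-3-bromobenzyne | BrC1=CC(OCc2ccccc2)=CC#C1 | intermediate
31 | O-[5-(benzyloxy)-3-bromo-2-phenylide] oxetanium zwitterion of 24 | [O+]1(c2cc(OCc3ccccc3)cc(Br)[c-]2)C[C@H]([C@@H]1c1cc([C@@H]2COc3cc(OCc4ccccc4)ccc3C2)c(OCc2ccccc2)cc1OC)c1ccc(OC)c(OCc2ccccc2)c1OC | intermediate
32 | ring-opened zwitterion: aryl anion at C4a, 2,4-dialkoxybenzyl cation at C4 | Brc1cc(OCc2ccccc2)cc(OC[C@H]([CH+]c2cc([C@@H]3COc4cc(OCc5ccccc5)ccc4C3)c(OCc3ccccc3)cc2OC)c2ccc(OC)c(OCc3ccccc3)c2OC)[c-]1 | intermediate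
33 | (3R,4R)-7-(benzyloxy)-4-Ar1-3-Ar2-5-bromochromane (trans) | COc1cc(OCc2ccccc2)c([C@@H]2COc3cc(OCc4ccccc4)ccc3C2)cc1[C@@H]1c2c(Br)cc(OCc3ccccc3)cc2OC[C@H]1c1ccc(OC)c(OCc2ccccc2)c1OC | intermediate
34 | (3R,4S)-4-{4-hydroxy-5-[(3R)-7-hydroxychroman-3-yl]-2-methoxyphenyl}-3-(3-hydroxy-2,4-dimethoxyphenyl)chroman-7-ol | COc1cc(O)c([C@@H]2COc3cc(O)ccc3C2)cc1[C@@H]1c2ccc(O)cc2OC[C@H]1c1ccc(OC)c(O)c1OC | target

**Step count and risks**

Total steps: 20. Longest linear sequence: 11 (steps 1, 2, 3, 6, 7, 8, 14, 15, 16, 19, 20).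

Steps most likely to fail:

1. Step 19 (proposed new method). What may go wrong: the hindered oxetane oxygen may be arylated too slowly, so the aryne is consumed otherwise. The aryl anion may take the C3 proton from the cation (elimination to a stilbene ether) instead of closing the ring. Fluoride may open the oxetanium ion. The ortho-bromoaryl anion may expel bromide. Facial control in the ring closure may be incomplete.
Fallback with known chemistry, setting out from diol 22 and returning at target 34: Mitsunobu etherification of the primary hydroxyl with 3-(benzyloxy)phenol (PPh3, DIAD, THF, 0 °C) should give (1R,2R)-3-[3-(benzyloxy)phenoxy]-1-Ar1-2-Ar2-propan-1-ol F1. A catalytic Lewis acid (Sc(OTf)3, CH2Cl2, −40 °C) would then ionise the benzylic alcohol, and the tethered resorcinol ring should close C4a–C4 by intramolecular Friedel–Crafts alkylation para to its benzyloxy group, trans by the same A(1,3) argument. This gives the bromine-free tetrabenzyl ether (3R,4S)-7-(benzyloxy)-4-Ar1-3-Ar2-chromane F2, which the hydrogenolysis of step 20 converts into 34. O1–C2 and C4a–C4 are then made in two classical steps and no aryne is used.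

2. Step 16. What may go wrong: Grob fragmentation of the γ-tosyloxy benzylic alkoxide back to aldehyde 11 and a styrene, and acid-induced ring opening of the electron-rich 2-aryloxetane during isolation.
Fallback, setting out from diol 22 and returning at oxetane 24: the ring closure is changed from anionic sulfonate displacement to a neutral intramolecular Mitsunobu redox dehydration (PPh3, DIAD, toluene, 0 → 60 °C). The primary hydroxyl is activated as an alkoxyphosphonium ion and displaced by the benzylic hydroxyl with retention at the carbinol carbon, so the free γ-sulfonyloxy alkoxide that fragments is never formed. No new compound is made on the way.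

3. Step 14. What may go wrong: sluggish addition of the magnesium enolate to the electron-rich, ortho-alkoxy aldehyde, retro-aldol before silyl trapping, and erosion of the α-aryl stereocentre by re-enolisation under triethylamine.
Fallback, setting out from acid 16 and returning at 33:
- Acid 16 is attached to (S)-4-benzyloxazolidin-2-one (step 13 protocol) to give (S)-4-benzyl-3-{[3-(benzyloxy)-2,4-dimethoxyphenyl]acetyl}oxazolidin-2-one F3.
- Kinetic boron enolisation (Bu2BOTf, i-Pr2NEt, CH2Cl2, −78 °C) and addition to aldehyde 11 through the closed chair transition state should give the Evans syn adduct (4S)-4-benzyl-3-[(2S,3S)-3-Ar1-2-Ar2-3-hydroxypropanoyl]oxazolidin-2-one F4, with the same configuration at the later C3 and the opposite carbinol configuration.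
- LiBH4 reduction gives the syn diol (1S,2R)-1-Ar1-2-Ar2-propane-1,3-diol F5.
- The step 16 protocol gives the primary tosylate (2R,3S)-3-Ar1-2-Ar2-3-hydroxypropyl 4-methylbenzenesulfonate F6 and then the cis-oxetane (2S,3R)-2-Ar1-3-Ar2-oxetane F7.
- F7 is submitted to step 19, where the carbinol stereocentre is erased at the cation stage, and the route is rejoined at 33.

Further compounds
F1 | step 19 | (1R,2R)-3-[3-(benzyloxy)phenoxy]-1-Ar1-2-Ar2-propan-1-ol | O(C[C@H]([C@@H](O)c1cc([C@@H]2COc3cc(OCc4ccccc4)ccc3C2)c(OCc2ccccc2)cc1OC)c1ccc(OC)c(OCc2ccccc2)c1OC)c1cccc(OCc2ccccc2)c1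
F2 | step 19 | (3R,4S)-7-(benzyloxy)-4-Ar1-3-Ar2-chromane | COc1cc(OCc2ccccc2)c([C@@H]2COc3cc(OCc4ccccc4)ccc3C2)cc1[C@@H]1c2ccc(OCc3ccccc3)cc2OC[C@H]1c1ccc(OC)c(OCc2ccccc2)c1OC
F0 | step 16 | none | none
F3 | step 14 | (S)-4-benzyl-3-{[3-(benzyloxy)-2,4-dimethoxyphenyl]acetyl}oxazolidin-2-one | COc1ccc(CC(=O)N2[C@@H](Cc3ccccc3)COC2=O)c(OC)c1OCc1ccccc1
F4 | step 14 | (4S)-4-benzyl-3-[(2S,3S)-3-Ar1-2-Ar2-3-hydroxypropanoyl]oxazolidin-2-one | O=C(N1[C@@H](Cc2ccccc2)COC1=O)[C@H]([C@H](O)c1cc([C@@H]2COc3cc(OCc4ccccc4)ccc3C2)c(OCc2ccccc2)cc1OC)c1ccc(OC)c(OCc2ccccc2)c1OC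
F5 | step 14 | (1S,2R)-1-Ar1-2-Ar2-propane-1,3-diol | OC[C@H]([C@H](O)c1cc([C@@H]2COc3cc(OCc4ccccc4)ccc3C2)c(OCc2ccccc2)cc1OC)c1ccc(OC)c(OCc2ccccc2)c1OC
F6 | step 14 | (2R,3S)-3-Ar1-2-Ar2-3-hydroxypropyl 4-methylbenzenesulfonate | Cc1ccc(S(=O)(=O)OC[C@H]([C@H](O)c2cc([C@@H]3COc4cc(OCc5ccccc5)ccc4C3)c(OCc3ccccc3)cc2OC)c2ccc(OC)c(OCc3ccccc3)c2OC)cc1
F7 | step 14 | (2S,3R)-2-Ar1-3-Ar2-oxetane (cis) | O1C[C@H]([C@H]1c1cc([C@@H]2COc3cc(OCc4ccccc4)ccc3C2)c(OCc2ccccc2)cc1OC)c1ccc(OC)c(OCc2ccccc2)c1OC
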